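**Strategy.** Everything rests on the C13–C16 bond of ring D (C8, C14, C13, C16, C15). The C13 bridgehead carbinol next to the C16 exocyclic methylene is the imprint of a ketyl 1,2-vinyl shift, so ring D is made last. Allene photocycloaddition puts a methylenecyclobutane (C8, C14, C16, C15) on a C13-keto Δ8(14) enone. SmI2 then moves C16 from C14 to C13, turning the four-membered ring into the five-membered ring and setting carbinol and methylene in one operation. The enone, an A/B/C tricycle carrying the 19,20-lactone, comes from andrographolide by carbonyl-ene closure of ring C, ozonolysis–aldol contraction of ring B and amide-directed C20–H lactonisation.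

Key step: step 18

Remark 1: andrographolide, a commercial ent-labdane, is taken as starting material; it already holds C4, C5, C9 and C10 in the configuration of the target, and these centres are not touched.

Remark 2: atoms carry the numbers of the target throughout (the exocyclic methylene carbon on C8 of 1–5 is the later C14; the carbon added in step 3 is C13). "β" is the face of H5 and C18; "α" is the face of C19 and C20. The C13 carbinol centre made in step 4 is expected as an epimer mixture, is drawn without descriptor in 6–8 and 10–16, and is erased in step 14. Enol ether 4 is an E/Z mixture.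

**Step 1**
Reactants: 1 andrographolide
Product: 2 andrographolide 3,19-acetonide
Conditions: 2,2-dimethoxypropane, PPTS (cat.), acetone, 40 °C
Reagents that add atoms: 2,2-dimethoxypropane, COC(C)(C)OC
Why: Acid-catalysed transacetalisation (acetonide protection) ties the C3 hydroxyl and the C19 hydroxymethyl, which sit cis on neighbouring carbons, into a 1,3-dioxane without touching a stereocentre.

**Step 2**
Reactants: 2 andrographolide 3,19-acetonide
Product: 3 acetonide C12 aldehyde
Conditions: KMnO4, MgSO4, THF/H2O, −10 °C
Reagents that add atoms: potassium permanganate, [K+].[O-][Mn](=O)(=O)=O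
Why: Permanganate oxidative cleavage should attack the electron-poor alkylidene-lactone double bond much faster than the isolated exocyclic alkene on C8, cutting off the butenolide and leaving C12 as the aldehyde.

**Step 3**
Reactants: 3 acetonide C12 aldehyde
Product: 5 diol C13 aldehyde, via methyl enol ether 4 (not isolated)
Conditions: Ph3P(CH2OMe)Cl, KN(SiMe3)2, THF, 0 °C; then 2 M HCl, THF, rt
Reagents that add atoms: (methoxymethyl)triphenylphosphonium chloride, [Cl-].COC[P+](c1ccccc1)(c1ccccc1)c1ccccc1; water, O
Why: Wittig methoxymethylenation followed by acid hydrolysis of the enol ether is the standard one-carbon aldehyde homologation (it brings in C13), and the same acid should remove the acetonide.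

**Step 4**
Reactants: 5 diol C13 aldehyde
Product: 6 tricyclic triol
Conditions: Me2AlCl (excess), CH2Cl2, −78 → 0 °C
Reagents that add atoms: none
Why: Lewis-acid-promoted type 2 intramolecular carbonyl-ene reaction: the exocyclic methylene carbon (C14) bonds to the C13 aldehyde through a six-membered transition state that takes its hydrogen from C7, which closes ring C and leaves the alkene at C7=C8; the C13 carbinol configuration is of no consequence.

**Step 5**
Reactants: 6 tricyclic triol
Product: 7 dihydroxy nitrile
Conditions: TEMPO (cat.), PhI(OAc)2, NH4OAc, MeCN/H2O, rt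
Reagents that add atoms: ammonium acetate, [NH4+].CC(=O)[O-]
Why: Oxoammonium oxidation is selective for the primary C19 alcohol over the two secondary ones, and the aldehyde should be oxidised on through its N–H imine to the nitrile in the same flask (oxidative alcohol-to-nitrile conversion).

**Step 6**
Reactants: 7 dihydroxy nitrile
Product: 8 silyl ether nitrile
Conditions: TBSCl, imidazole, DMF, 0 °C
Reagents that add atoms: tert-butyldimethylsilyl chloride, CC(C)(C)[Si](C)(C)Cl
Why: Silyl ether formation should take place at the unhindered C13 hydroxyl well before the C3 hydroxyl, which is flanked by the quaternary C4.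

**Step 7**
Reactants: 8 silyl ether nitrile
Product: 10 ring B contracted enal, via seco keto aldehyde 9 (not isolated)
Conditions: O3, CH2Cl2/MeOH, −78 °C; Me2S; then piperidine, AcOH, toluene, 60 °C
Reagents that add atoms: ozone, [O-][O+]=O
Why: Ozonolysis of the only alkene gives the C8 ketone and the C7 aldehyde, and amine-catalysed intramolecular aldol condensation (the C6 enamine of the aldehyde adds to the C8 ketone, 5-exo-trig, then dehydration) should close the five-membered ring B with C7 left outside the ring.

**Step 8**
Reactants: 10 ring B contracted enal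
Product: 11 enoic acid
Conditions: NaClO2, NaH2PO4, 2-methylbut-2-ene, t-BuOH/H2O, rt
Reagents that add atoms: sodium chlorite, [Na+].[O-]Cl=O
Why: Pinnick oxidation converts the conjugated aldehyde into the carboxylic acid without touching the hydroxyl, silyl ether or nitrile.

**Step 9**
Reactants: 11 enoic acid
Product: 12 methyl enoate
Conditions: Me3SiCHN2, MeOH/toluene, 0 °C
Reagents that add atoms: (trimethylsilyl)diazomethane, C[Si](C)(C)C=[N+]=[N-]
Why: O-Methylation of the carboxylic acid by diazomethane released from the silyl reagent in methanol gives the C7 methyl ester under neutral conditions.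

**Step 10**
Reactants: 12 methyl enoate
Product: 13 2-ene
Conditions: Burgess reagent (methyl N-(triethylammoniumsulfonyl)carbamate), toluene, 80 °C
Reagents that add atoms: none
Why: Burgess dehydration (syn elimination through the sulfamate ester) can only use a hydrogen on C2 because C4 is quaternary, and the electron-withdrawing nitrile on C4 should suppress cationic Wagner–Meerwein shifts, so the C2=C3 alkene is expected.

**Step 11**
Reactants: 13 2-ene
Product: 14 2β-alcohol
Conditions: 9-BBN, THF, 65 °C; then H2O2, aq. NaOH, 0 °C
Reagents that add atoms: hydrogen peroxide, OO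
Why: Hydroboration–oxidation: the bulky borane should place boron on C2, away from the quaternary C4, and add from the β face because the α face is covered by the axial nitrile on C4 and the axial methyl on C10, which sets the equatorial 2β hydroxyl; the tetrasubstituted enoate does not react.

**Step 12**
Reactants: 14 2β-alcohol
Product: 15 2β-acetate
Conditions: Ac2O, pyridine, DMAP (cat.), CH2Cl2, rt
Reagents that add atoms: acetic anhydride, CC(=O)OC(C)=O
Why: Acetylation protects the C2 hydroxyl as an ester, which also lowers the reactivity of the C2–H bond towards the electrophilic radical of step 16.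

**Step 13**
Reactants: 15 2β-acetate
Product: 16 13-alcohol
Conditions: HF·pyridine, THF, 0 °C → rt
Reagents that add atoms: none
Why: Fluoride cleavage of the silyl ether frees the C13 hydroxyl under conditions that leave acetate, methyl ester and nitrile intact.

**Step 14**
Reactants: 16 13-alcohol
Product: 18 enone nitrile, via deconjugated ketone 17 (not isolated)
Conditions: Dess–Martin periodinane, NaHCO3, CH2Cl2, rt; then DBU (cat.), CH2Cl2, rt
Reagents that add atoms: none
Why: Dess–Martin oxidation gives the C13 ketone, and base-mediated conjugation (deprotonation at C14, reprotonation at C6) should move the double bond to C8=C14, the arrangement preferred in Hagemann's ester; C6 is set under thermodynamic control with the ester β, trans to the C5–C4 bond.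

**Step 15**
Reactants: 18 enone nitrile
Product: 19 enone amide
Conditions: [PtH(PMe2OH)(PMe2O)2H] (cat.), EtOH/H2O, 80 °C
Reagents that add atoms: water, O
Why: Platinum-catalysed nitrile hydration runs under neutral conditions and is known to convert hindered tertiary nitriles into primary amides without touching esters or enones.

**Step 16**
Reactants: 19 enone amide
Product: 21 enone lactone, via iminolactone 20 (not isolated)
Conditions: PhI(OAc)2, I2, 1,2-dichloroethane, visible light (tungsten lamp), rt; then 1 M HCl, THF, rt
Reagents that add atoms: water, O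
Why: Hofmann–Löffler–Freytag-type lactonisation: the N-iodoamide formed in the flask gives an amidyl radical that should abstract hydrogen from the C20 methyl, which is 1,3-diaxial to C19 (seven-membered transition state); the C20 iodide is displaced by the amide oxygen and the iminolactone is hydrolysed, while C6–H (next to the ester) and C2–H (next to the acetoxy group) are polarity-mismatched and less well placed.

**Step 17**
Reactants: 21 enone lactone
Product: 22 photoadduct
Conditions: allene (excess), THF, hν (medium-pressure Hg lamp, Pyrex filter), −78 °C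
Reagents that add atoms: allene, C=C=C
Why: Enone–allene [2+2] photocycloaddition through the enone triplet: head-to-head regiochemistry bonds the central allene carbon (C16) to C14 and a terminal carbon (C15) to C8, and addition should occur on the β face of C8, syn to H9, to give the cis-hydrindane and the cis-fused cyclobutane, which sets C8 (C14 follows from the cis fusion).

**Step 18**
Reactants: 22 photoadduct
Product: 23 target gibberellin methyl ester 2-acetate
Conditions: SmI2, t-BuOH, HMPA, THF, −78 → 0 °C
Reagents that add atoms: none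
Why: SmI2 reduces the C13 ketone to a ketyl radical that attacks C16 of the neighbouring exocyclic alkene (3-exo-trig); the cyclopropylcarbinyl radical reopens by breaking C14–C16, so C16 has moved from C14 to C13, and the C14 radical is reduced by a second SmI2 and protonated by t-BuOH to the C14 methylene. The closest known reaction type is the homoallyl-radical (1,2-vinyl) rearrangement of β,γ-unsaturated ketones under ketyl conditions, which is known to turn enone–allene photoadducts into methylenebicyclo[3.2.1]octanols. Ring D (C8, C14, C13, C16, C15) is closed by the C13–C16 bond in a 3-exo-trig attack followed by ring opening, a net one-carbon expansion of the four-membered ring (C8, C14, C16, C15). The only new stereocentre, C13, is fixed by the substrate: C16 is held on the β face by the C15–C8 tether and can reach only that face of C13, while C14 loses its stereocentre. The step needs the vinyl shift to win over β-scission of the C8–C14 cyclobutane bond and over plain ketone reduction; the C14–C16 bond lies parallel to the ketyl orbital, its direct scission would give a vinyl radical, and relief of cyclobutane strain pulls the equilibrium towards the C14 radical. Lactone, acetate and methyl ester are not reduced by SmI2 in THF in the absence of water.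

**Step 19**
Reactants: 23 target gibberellin methyl ester 2-acetate
Product: 25 target gibberellin, via seco hydroxy diacid 24 (not isolated)
Conditions: 2 M KOH, MeOH/H2O, 65 °C; then 1 M HCl to pH 3, 0 °C
Reagents that add atoms: potassium hydroxide, [K+].[OH-]
Why: Saponification removes the acetate and the C7 methyl ester and opens the lactone, and on mild acidification the 1,3-diaxial C20 hydroxyl and C19 acid should close again to the δ-lactone; the base-stable tertiary allylic C13 alcohol and the thermodynamically preferred 6β acid are not affected.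

**Compound list**

1 | andrographolide, (3E,4S)-3-{2-[(1R,4aS,5R,6R,8aS)-6-hydroxy-5-(hydroxymethyl)-5,8a-dimethyl-2-methylidenedecahydronaphthalen-1-yl]ethylidene}-4-hydroxyoxolan-2-one | C[C@@]12CC[C@@H](O)[C@@](C)(CO)[C@H]1CCC(=C)[C@H]2C/C=C3\[C@H](O)COC3=O | starting material
2 | andrographolide 3,19-acetonide (isopropylidene acetal across O3 and O19) | C[C@@]12CC[C@H]3OC(C)(C)OC[C@@]3(C)[C@H]1CCC(=C)[C@H]2C/C=C4\[C@H](O)COC4=O | intermediate
3 | acetonide C12 aldehyde (decalin of 2 with CH2CHO on C9, exocyclic methylene on C8) | C[C@@]12CC[C@H]3OC(C)(C)OC[C@@]3(C)[C@H]1CCC(=C)[C@H]2CC=O | intermediate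
4 | methyl enol ether (CH2CH=CHOMe on C9, E/Z mixture, acetonide in place) | C[C@@]12CC[C@H]3OC(C)(C)OC[C@@]3(C)[C@H]1CCC(=C)[C@H]2CC=COC | intermediate
5 | diol C13 aldehyde (free C3 hydroxyl and C19 hydroxymethyl, CH2CH2CHO on C9, exocyclic methylene on C8) | C[C@@]12CC[C@@H](O)[C@@](C)(CO)[C@H]1CCC(=C)[C@H]2CCC=O | intermediate
6 | tricyclic triol (ring C closed, C7=C8 alkene, hydroxyls at C3, C13 and C19, C13 epimers) | C[C@@]12CC[C@@H](O)[C@@](C)(CO)[C@H]1CC=C3CC(O)CC[C@H]32 | intermediate
7 | dihydroxy nitrile (as 6, C19 now the nitrile on C4) | C[C@@]12CC[C@@H](O)[C@@](C)(C#N)[C@H]1CC=C3CC(O)CC[C@H]32 | intermediate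
8 | silyl ether nitrile (13-O-tert-butyldimethylsilyl ether of 7) | C[C@@]12CC[C@@H](O)[C@@](C)(C#N)[C@H]1CC=C3CC(O[Si](C)(C)C(C)(C)C)CC[C@H]32 | intermediate
9 | seco keto aldehyde (C7–C8 cleaved: C8 ketone in ring C, CH2CHO on C5) | C[C@]1(CC[C@@H](O)[C@@](C)(C#N)[C@H]1CC=O)[C@@H]1CCC(O[Si](C)(C)C(C)(C)C)CC1=O | intermediate
10 | ring B contracted enal (five-membered ring B, C6=C8 alkene, formyl C7 on C6) | C[C@@]12CC[C@@H](O)[C@@](C)(C#N)[C@H]1C(C=O)=C3CC(O[Si](C)(C)C(C)(C)C)CC[C@H]32 | intermediate
11 | enoic acid (C7 carboxylic acid on C6=C8) | C[C@@]12CC[C@@H](O)[C@@](C)(C#N)[C@H]1C(C(=O)O)=C3CC(O[Si](C)(C)C(C)(C)C)CC[C@H]32 | intermediate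
12 | methyl enoate (C7 methyl ester, C3 hydroxyl free) | C[C@@]12CC[C@@H](O)[C@@](C)(C#N)[C@H]1C(C(=O)OC)=C3CC(O[Si](C)(C)C(C)(C)C)CC[C@H]32 | intermediate
13 | 2-ene (C2=C3 alkene in ring A) | C[C@@]12CC=C[C@@](C)(C#N)[C@H]1C(C(=O)OC)=C3CC(O[Si](C)(C)C(C)(C)C)CC[C@H]32 | intermediate
14 | 2β-alcohol (equatorial hydroxyl on C2, trans to the C4 nitrile and the C10 methyl) | C[C@@]12C[C@H](O)C[C@@](C)(C#N)[C@H]1C(C(=O)OC)=C3CC(O[Si](C)(C)C(C)(C)C)CC[C@H]32 | intermediate
15 | 2β-acetate | C[C@@]12C[C@H](OC(C)=O)C[C@@](C)(C#N)[C@H]1C(C(=O)OC)=C3CC(O[Si](C)(C)C(C)(C)C)CC[C@H]32 | intermediate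
16 | 13-alcohol (2β-acetoxy, free C13 hydroxyl) | C[C@@]12C[C@H](OC(C)=O)C[C@@](C)(C#N)[C@H]1C(C(=O)OC)=C3CC(O)CC[C@H]32 | intermediate
17 | deconjugated ketone (C13 ketone, C6=C8 alkene) | C[C@@]12C[C@H](OC(C)=O)C[C@@](C)(C#N)[C@H]1C(C(=O)OC)=C3CC(=O)CC[C@H]32 | intermediate
18 | enone nitrile (C13 ketone conjugated with C8=C14, 6β-methoxycarbonyl, H6 α) | C[C@@]12C[C@H](OC(C)=O)C[C@@](C)(C#N)[C@H]1[C@H](C(=O)OC)C3=CC(=O)CC[C@H]32 | intermediate
19 | enone amide (C19 primary carboxamide) | C[C@@]12C[C@H](OC(C)=O)C[C@@](C)(C(N)=O)[C@H]1[C@H](C(=O)OC)C3=CC(=O)CC[C@H]32 | intermediate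
20 | iminolactone (cyclic imidate C19(=NH)–O–C20) | O=C1C=C2[C@@H](C(=O)OC)[C@H]3[C@]4(COC(=N)[C@]3(C)C[C@@H](OC(C)=O)C4)[C@@H]2CC1 | intermediate
21 | enone lactone (19,20-δ-lactone, 2β-acetate, 7-methyl ester, Δ8(14)-13-one) | O=C1C=C2[C@@H](C(=O)OC)[C@H]3[C@]4(COC(=O)[C@]3(C)C[C@@H](OC(C)=O)C4)[C@@H]2CC1 | intermediate
22 | photoadduct (methylenecyclobutane C8, C14, C16, C15 cis-fused to ring C, C15 β on C8, exocyclic C16=C17, C13 ketone) | C=C1C[C@]23[C@H]1C(=O)CC[C@H]2[C@]12COC(=O)[C@](C)(C[C@@H](OC(C)=O)C1)[C@H]2[C@@H]3C(=O)OC | intermediate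
23 | target gibberellin methyl ester 2-acetate (2β-acetoxy, 13-hydroxy, C16 exocyclic methylene, C7 methyl ester, 19,20-δ-lactone) | C=C1C[C@]23C[C@@]1(O)CC[C@H]2[C@]12COC(=O)[C@](C)(C[C@@H](OC(C)=O)C1)[C@H]2[C@@H]3C(=O)OC | intermediate
24 | seco hydroxy diacid (2β,13,20-trihydroxy-7,19-dioic acid, dipotassium salt in the flask) | C=C1C[C@]23C[C@@]1(O)CC[C@H]2[C@]1(CO)C[C@H](O)C[C@@](C)(C(=O)O)[C@H]1[C@@H]3C(=O)O | intermediate
25 | target gibberellin (2β,13-dihydroxy gibberellin with C16 exocyclic methylene, free C7 carboxylic acid and 19,20-δ-lactone; systematic name ent-2α,13,20-trihydroxygibberell-16-ene-7,19-dioic acid 19,20-lactone) | C=C1C[C@]23C[C@@]1(O)CC[C@H]2[C@]12COC(=O)[C@](C)(C[C@@H](O)C1)[C@H]2[C@@H]3C(=O)O | target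

**Total step count:** 19. **Longest linear sequence:** 19 steps (fully linear from 1).

**Steps most likely to fail**

Step 16 (C20–H lactonisation). The primary amide may undergo a Hofmann-type rearrangement under the hypervalent iodine oxidant, or the amidyl radical may abstract hydrogen at C6 or C2 instead of C20. The fallback replaces radical hydrogen transfer by acyl nitrene C–H insertion; it sets out from 19 and comes back at 21. Nitrosative deamination of 19 (t-BuONO, AcOH) should give the C19 carboxylic acid F1. Diphenylphosphoryl azide and Et3N convert it into the acyl azide F2. Irradiation at 254 nm in CH2Cl2 at −40 °C, below the onset of the Curtius rearrangement, should let the acyl nitrene insert into the 1,3-diaxial C20–H bond to give the δ-lactam F3. N-Nitrosation (N2O4, NaOAc) gives the N-nitrosolactam F4, which on warming in toluene should rearrange with loss of N2 to lactone 21.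

Step 18 (ketyl ring expansion). The ketyl may open the C8–C14 cyclobutane bond by β-scission or simply be reduced to the carbinol instead of undergoing the vinyl shift. The fallback uses an anionic 1,2-shift in place of the radical one, still making ring D by one-carbon expansion of the same cyclobutane; it sets out from 22 and comes back at 23. Under equilibrating conditions (KN(SiMe3)2, THF) 22 should give the extended enolate by loss of the C14 hydrogen, which is both α to the ketone and allylic. Hydroxylation with 2-(phenylsulfonyl)-3-phenyloxaziridine gives the 14-hydroxy ketone F5. α-Ketol rearrangement (Al(Ot-Bu)3, toluene, heat) should move the vinyl carbon C16 from C14 to C13 with relief of ring strain and give the 13-hydroxy-14-ketone F6. NaBH4 reduces the C14 ketone to the 13,14-diol F7. The secondary C14 hydroxyl is converted into the phenyl thionocarbonate F8 (PhOC(S)Cl, DMAP), and Barton–McCombie deoxygenation (Bu3SnH, AIBN) gives 23.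

Step 11 (hydroboration). The inductive pull of the nitrile may steer boron to C3, or addition to the hindered alkene may be too slow. The fallback replaces hydroboration by dihydroxylation and deoxygenation; it sets out from 13 and comes back at 15. OsO4 (cat.) with N-methylmorpholine N-oxide should add to the β face of the C2=C3 alkene, the enoate being inert, to give the 2β,3β-diol F9. Ac2O in pyridine should acetylate only the equatorial C2 hydroxyl, the axial C3 hydroxyl being neopentyl, to give the monoacetate F10. PhOC(S)Cl with DMAP at elevated temperature gives the C3 phenyl thionocarbonate F11, and Bu3SnH with AIBN removes the C3 oxygen to give 15.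

**Further compounds**

F1 | step 16 | C19 carboxylic acid of the enone series (2β-acetate, 7-methyl ester) | C[C@@]12C[C@H](OC(C)=O)C[C@@](C)(C(=O)O)[C@H]1[C@H](C(=O)OC)C3=CC(=O)CC[C@H]32
F2 | step 16 | C19 acyl azide | C[C@@]12C[C@H](OC(C)=O)C[C@@](C)(C(=O)N=[N+]=[N-])[C@H]1[C@H](C(=O)OC)C3=CC(=O)CC[C@H]32
F3 | step 16 | 19,20-δ-lactam (C19(=O)–NH–C20) | O=C1C=C2[C@@H](C(=O)OC)[C@H]3[C@]4(CNC(=O)[C@]3(C)C[C@@H](OC(C)=O)C4)[C@@H]2CC1
F4 | step 16 | N-nitroso-19,20-lactam | O=C1C=C2[C@@H](C(=O)OC)[C@H]3[C@]4(CN(N=O)C(=O)[C@]3(C)C[C@@H](OC(C)=O)C4)[C@@H]2CC1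
F5 | step 18 | 14-hydroxy photoadduct (hydroxyl on the cyclobutane carbon C14, cis ring fusion kept) | C=C1C[C@]23[C@@]1(O)C(=O)CC[C@H]2[C@]12COC(=O)[C@](C)(C[C@@H](OC(C)=O)C1)[C@H]2[C@@H]3C(=O)OC
F6 | step 18 | 13-hydroxy-14-ketone with ring D formed | C=C1C[C@]23C(=O)[C@@]1(O)CC[C@H]2[C@]12COC(=O)[C@](C)(C[C@@H](OC(C)=O)C1)[C@H]2[C@@H]3C(=O)OC
F7 | step 18 | 13,14-diol (C14 epimers) | C=C1C[C@]23C(O)[C@@]1(O)CC[C@H]2[C@]12COC(=O)[C@](C)(C[C@@H](OC(C)=O)C1)[C@H]2[C@@H]3C(=O)OC
F8 | step 18 | 14-O-(phenoxythiocarbonyl) derivative of F7 | C=C1C[C@]23C(OC(=S)Oc4ccccc4)[C@@]1(O)CC[C@H]2[C@]12COC(=O)[C@](C)(C[C@@H](OC(C)=O)C1)[C@H]2[C@@H]3C(=O)OC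
F9 | step 11 | 2β,3β-diol | C[C@@]12C[C@H](O)[C@H](O)[C@@](C)(C#N)[C@H]1C(C(=O)OC)=C3CC(O[Si](C)(C)C(C)(C)C)CC[C@H]32
F10 | step 11 | 2β-acetoxy-3β-alcohol | C[C@@]12C[C@H](OC(C)=O)[C@H](O)[C@@](C)(C#N)[C@H]1C(C(=O)OC)=C3CC(O[Si](C)(C)C(C)(C)C)CC[C@H]32
F11 | step 11 | 2β-acetoxy-3β-O-(phenoxythiocarbonyl) derivative | C[C@@]12C[C@H](OC(C)=O)[C@H](OC(=S)Oc4ccccc4)[C@@](C)(C#N)[C@H]1C(C(=O)OC)=C3CC(O[Si](C)(C)C(C)(C)C)CC[C@H]32
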